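The small charge of free nucleophile was where I started.

electrophile 0.20 M; protonated nucleophile 2.00 equiv; time 6.0 h

    electrophile ⇌ dormant form (K1 = 0.592, k1 = 3.69 × 10⁻⁵ s⁻¹)
    electrophile → decomposition product (k2 = 3.23 × 10⁻⁸ s⁻¹)
    nucleophile + acid set free ⇌ protonated nucleophile, settled at all times (K3 = 13000 M⁻¹)
    electrophile + acid set free → side product (k4 = 2.08 × 10⁻⁴ M⁻¹ s⁻¹)
    acid set free + free base ⇌ salt of the base (K5 = 47000 M⁻¹, k5 = 0.0193 M⁻¹ s⁻¹)
    electrophile + nucleophile → acid set free + target (k6 = 0.0202 M⁻¹ s⁻¹)

- the equivalents of free base at which the part of the electrophile that has reacted at 6.0 h is just 80%

In this flask, before any base had acted, the protonated nucleophile split into equal amounts of nucleophile and acid set free, which I reckoned gave [nucleophile] = 5.55 mM.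

Was that level fast enough? It gave the electrophile a pseudo-first-order half-life of 1.72 h, so the run held 3.49 half-lives, and speed looked sufficient as long as the level held.

Could it hold by itself? The electrophile to be used was 160 mM, far more than that free nucleophile. Nucleophile therefore had to keep coming out of its protonated form. Each target used one nucleophile and set free one acid, and the nucleophile that replaced it came out of its protonated form with one more acid, so by my count free base, the limiting reagent, had to take up two acids per target to hold [nucleophile] up.

How much target was needed? I counted the dormant form as reacted and took it at balance, [dormant form] = K1[electrophile]. That was 11.8% of the charge, and I set down the remaining 68.2% as target, leaving the side product and the decomposition product out of this estimate. My base count, twice the target per electrophile charged, came to 1.36 equivalents.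

The forecast gave 0.95 equiv, noting that “the base removes acid slowly”; it differs from my count.

The simulation gave 1.25 equiv, below my count and above the forecast. At 6.00 h the free base in this flask had a half-life of 0.87 h by the forward rate of its reaction with acid set free, short against the run of 6.0 h. With a quarter more free base, the part reacted stood at 85.8%; for that part the base count gives 1.55 equivalents, against 1.56 charged.

The constants used here belong to no real substance; the run is a simulation.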